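The spiro-γ-lactone (ring D) is built last-but-five by a [3+2] annulation on a 9,13-epoxy-16-oic acid: the C13 enediolate is alkylated by a two-carbon 1,2-dielectrophile and the carboxylate closes the ring, so C13–C14 and C15–O form in one operation. The dielectrophile hangs on a temporary sulfate tether from O20. Because C10 and C13 are 1,3-related across the oxygen of the tetrahydrofuran (ring C: O, C9, C11, C12, C13), C14 can only arrive on the C10 face of C13. The precursor, a cis-fused decalin carrying that tether, comes from a Diels–Alder reaction of a chiral 2-carbomethoxycyclohexenone.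

Key step: step 15

Remark 1: labdane numbering is used (ring A C1–C5/C10, ring B C5–C10, C18 methyl and C19 on C4, C17 methyl on C8, C20 on C10); β is the decalin face that carries C20.
Remark 2: in the target SMILES H5 lies on the same face as C20, C19 and O6, so rings A/B are cis-fused and the 19,6-lactone is trans-fused to both; the route is planned for exactly this (4S,5S,6R,8R,9R,10S,13R) isomer.
Remark 3: (R)-4-(tert-butyldimethylsilyloxy)cyclohex-2-en-1-one is taken as commercially available.

Step 1
Reactants: 1 (R)-4-(tert-butyldimethylsilyloxy)cyclohex-2-en-1-one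
Product: 2 (4R,6R)-4-(tert-butyldimethylsilyloxy)-6-methylcyclohex-2-en-1-one
Conditions: LiN(i-Pr)2, THF, −78 °C; MeI, −78 → −40 °C
Reagents that add atoms: iodomethane CI
Why: Kinetic α′-deprotonation gives the cross-conjugated lithium enolate, and enolate alkylation should place the methyl group trans to the pseudoaxial C4 silyloxy group (1,3-induction), which sets the future C8 as R.

Step 2
Reactants: 2 (4R,6R)-4-(tert-butyldimethylsilyloxy)-6-methylcyclohex-2-en-1-one
Product: 3 (4R,6R)-4-(tert-butyldimethylsilyloxy)-2-iodo-6-methylcyclohex-2-en-1-one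
Conditions: I2, pyridine, CH2Cl2, 0 → 25 °C
Reagents that add atoms: iodine II
Why: α-Iodination of the enone by conjugate addition of pyridine, iodination of the enolate and elimination (Baylis–Hillman-type mechanism) should touch no stereocenter.

Step 3
Reactants: 3 (4R,6R)-4-(tert-butyldimethylsilyloxy)-2-iodo-6-methylcyclohex-2-en-1-one
Product: 4 methyl (3R,5R)-3-(tert-butyldimethylsilyloxy)-5-methyl-6-oxocyclohex-1-ene-1-carboxylate
Conditions: PdCl2(PPh3)2 (cat.), CO (1 atm), MeOH, i-Pr2NEt, DMF, 40 °C
Reagents that add atoms: carbon monoxide [C-]#[O+]; methanol CO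
Why: Palladium-catalysed methoxycarbonylation of the vinyl iodide (oxidative addition, CO insertion, methanolysis) should give the doubly activated dienophile, the weak amine base leaving C8 unepimerised.

Step 4
Reactants: 5 pent-1-en-3-one
Product: 6 (Z)-3-(trimethylsilyloxy)penta-1,3-diene
Conditions: Me3SiOTf, Et3N, Et2O, 0 °C
Reagents that add atoms: trimethylsilyl trifluoromethanesulfonate C[Si](C)(C)OS(=O)(=O)C(F)(F)F
Why: Soft enolisation and O-silylation of the ethyl ketone should give the 2-silyloxydiene, mainly as the Z enol ether whose methyl group points away from the vinyl group.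

Step 5
Reactants: 4 methyl (3R,5R)-3-(tert-butyldimethylsilyloxy)-5-methyl-6-oxocyclohex-1-ene-1-carboxylate; 6 (Z)-3-(trimethylsilyloxy)penta-1,3-diene
Product: 7 cis-decalin Diels–Alder adduct
Conditions: toluene, 60 °C
Reagents that add atoms: none
Why: In this Diels–Alder reaction the methyl-bearing nucleophilic diene terminus should bond to the β-carbon C5 and the diene should add anti to the C6 silyloxy group, so that H5, the C10 ester and O6 end up on one face of a cis-fused decalin, while C4 is set only provisionally (ketone-endo) and is renewed in step 8.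

Step 6
Reactants: 7 cis-decalin Diels–Alder adduct
Product: 8 C9 carbinol trimethylsilyl ether
Conditions: CH2=CHCH2CH2MgBr, CeCl3, THF, −78 °C; then Me3SiOTf, 2,6-lutidine, −78 → 0 °C
Reagents that add atoms: but-3-enylmagnesium bromide C=CCC[Mg]Br; trimethylsilyl trifluoromethanesulfonate C[Si](C)(C)OS(=O)(=O)C(F)(F)F
Why: 1,2-Addition of the non-basic organocerium reagent to the hindered C9 ketone should occur on the convex β-face of the cis-decalin, anti to the C8 methyl group and to ring A, which puts C11 β and the oxygen α, and the alkoxide is silylated at once so that the β-alkoxy ester cannot undergo retro-aldol cleavage in the basic steps that follow.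

Step 7
Reactants: 8 C9 carbinol trimethylsilyl ether
Product: 9 Δ1-3-ketone
Conditions: 2-iodoxybenzoic acid (IBX), 4-methoxypyridine N-oxide, DMSO, 25 °C
Reagents that add atoms: none
Why: Dehydrogenation of the trimethylsilyl enol ether by the hypervalent iodine oxidant (a metal-free Saegusa-type oxidation) should give the Δ1-3-ketone, in which C4 is the only enolisable carbon.

Step 8
Reactants: 9 Δ1-3-ketone
Product: 10 C4-quaternary enone
Conditions: LiN(i-Pr)2, THF, −78 °C; BnOCH2Cl, −78 → −40 °C
Reagents that add atoms: benzyl chloromethyl ether ClCOCc1ccccc1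
Why: α′-Deprotonation gives the C3–C4 enolate, and enolate C-alkylation on the convex β-face of ring A (anti to the C5–C6 bond, ring B lying under the α-face) should make C19 β and the methyl group α at the new quaternary C4.

Step 9
Reactants: 10 C4-quaternary enone
Product: 11 vinyl triflate
Conditions: LiBH(sec-Bu)3, THF, −78 °C; then PhNTf2, −78 → 0 °C
Reagents that add atoms: N-phenylbis(trifluoromethanesulfonimide) O=S(=O)(N(c1ccccc1)S(=O)(=O)C(F)(F)F)C(F)(F)F
Why: Conjugate hydride addition to the β-unsubstituted enone gives the C2–C3 enolate regiospecifically, and its O-sulfonylation (reductive triflation) should give the vinyl triflate without touching a stereocenter.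

Step 10
Reactants: 11 vinyl triflate
Product: 12 Δ2-alkene ester
Conditions: Pd(OAc)2 (cat.), PPh3, HCO2H, n-Bu3N, DMF, 60 °C
Reagents that add atoms: none
Why: Palladium-catalysed formate reduction of the vinyl triflate (oxidative addition, decarboxylation of formate to a hydride, reductive elimination) should remove the C3 oxygen and leave the Δ2 alkene.

Step 11
Reactants: 12 Δ2-alkene ester
Product: 14 9α,20-diol, via 20-ol 9-O-trimethylsilyl ether 13 (not isolated)
Conditions: LiAlH4, THF, 0 °C; then 1 M HCl, THF, 0 °C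
Reagents that add atoms: none
Why: Hydride reduction of the only carbonyl group, the neopentyl C20 ester, should give the primary alcohol, and the acidic work-up cleaves the tertiary trimethylsilyl ether while the hindered secondary silyl ether stays.

Step 12
Reactants: 14 9α,20-diol
Product: 15 20-O-(2-bromoethyl) sulfate
Conditions: SO2Cl2, BrCH2CH2OH, pyridine, CH2Cl2, −78 °C; then 14, pyridine, −40 → 0 °C
Reagents that add atoms: sulfuryl chloride O=S(=O)(Cl)Cl; 2-bromoethanol OCCBr
Why: O-Sulfonylation of the primary C20 alcohol by the preformed 2-bromoethyl chlorosulfate should give the mixed dialkyl sulfate, the tertiary C9 hydroxyl being too hindered to compete.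

Step 13
Reactants: 15 20-O-(2-bromoethyl) sulfate
Product: 16 tetrahydrofuran alcohol
Conditions: Co(modp)2 (cat.; modp = 1-morpholinocarbamoyl-4,4-dimethyl-1,3-pentanedionate), O2 (1 atm), t-BuOOH (cat.), i-PrOH, 55 °C
Reagents that add atoms: dioxygen O=O
Why: Mukaiyama aerobic oxidative cyclisation of the pent-4-en-1-ol unit (5-exo closure of O9 onto C13, oxygenation and in situ reduction at C16) should give the 2-hydroxymethyl tetrahydrofuran as a mixture of C13 epimers, which is harmless because C13 becomes planar in step 15.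

Step 14
Reactants: 16 tetrahydrofuran alcohol
Product: 18 tetrahydrofuran acid, via tetrahydrofuran aldehyde 17 (not isolated)
Conditions: TEMPO (cat.), PhI(OAc)2, MeCN/H2O, 25 °C
Reagents that add atoms: water O
Why: Oxoammonium-catalysed oxidation of the primary alcohol and then of the aldehyde hydrate should give the carboxylic acid and leave the dialkyl sulfate, the silyl ether and both alkenes untouched.

Step 15
Reactants: 18 tetrahydrofuran acid
Product: 21 (13R)-spirolactone C20 alcohol, via ten-membered cyclic sulfate 19 (not isolated), via spirolactone sulfate 20 (not isolated)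
Conditions: LiN(i-Pr)2 (2.2 equiv), THF, −78 → 0 °C; then H2SO4 (cat.), H2O, THF, 25 °C
Reagents that add atoms: none
Why: The base forms the carboxylate and then the C13 enediolate, the only enolisable site of 18; its carbon displaces bromide from the end of the sulfate tether (exo-tet closure of the temporary ten-membered ring of 19, forming C13–C14), the carboxylate oxygen then displaces the sulfate oxygen from the neighbouring carbon (5-exo-tet, forming C15–O and opening the temporary ring to 20), and dilute acid hydrolyses the sulfate monoester to the C20 alcohol. The closest known reaction type is the annulation of carboxylic acid enediolates with 1,2-dielectrophiles such as 1-bromo-2-chloroethane or cyclic sulfates to γ-butyrolactones; the delivery of the dielectrophile through a sulfate tether is the new design element. The new quaternary stereocenter C13 is controlled by the tether: the electrophile is anchored through O20 on C10, which is 1,3-related to C13 across the ring-C oxygen, so C14 can reach only the face of the planar enediolate that is syn to C10, and this is the 13R configuration whichever C13 epimer of 18 is used. The step needs facial selectivity at C13, C- over O-alkylation and attack at the bromide-bearing carbon; the tether secures the first, the soft enediolate carbon the second, and the third follows because attack at the sulfate-bearing carbon would demand an endocyclic SN2 geometry within a nine-membered ring.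

Step 16
Reactants: 21 (13R)-spirolactone C20 alcohol
Product: 22 C20 acetate
Conditions: Ac2O, pyridine, DMAP (cat.), CH2Cl2, 25 °C
Reagents that add atoms: acetic anhydride CC(=O)OC(C)=O
Why: Nucleophile-catalysed O-acylation of the primary neopentyl alcohol should give the C20 acetate.

Step 17
Reactants: 22 C20 acetate
Product: 23 C19 alcohol
Conditions: H2 (1 atm), Pd(OH)2/C, EtOAc, 25 °C
Reagents that add atoms: none
Why: Heterogeneous hydrogenation should saturate the Δ2 alkene and hydrogenolyse the benzyl ether to the C19 alcohol without forming a stereocenter.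

Step 18
Reactants: 23 C19 alcohol
Product: 25 C19 acid, via C19 aldehyde 24 (not isolated)
Conditions: TEMPO (cat.), NaOCl (cat.), NaClO2, MeCN/phosphate buffer pH 6.7, 35 °C
Reagents that add atoms: sodium chlorite [Na+].[O-]Cl=O
Why: Oxoammonium oxidation to the aldehyde and chlorite (Pinnick-type) oxidation in the same pot should give the hindered C19 acid under near-neutral conditions that spare the acetate, the lactone and the silyl ether.

Step 19
Reactants: 25 C19 acid
Product: 26 6β-hydroxy C19 acid
Conditions: HF·pyridine, THF, 0 → 25 °C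
Reagents that add atoms: none
Why: Fluoride-mediated cleavage of the secondary silyl ether should free the 6β-hydroxyl under conditions too mild for acyl migration from O20.

Step 20
Reactants: 26 6β-hydroxy C19 acid
Product: 28 target 20-acetoxy-9,13-epoxylabdane-19,6:16,15-diolide, via mixed anhydride 27 (not isolated)
Conditions: 2,4,6-Cl3C6H2COCl, Et3N, THF, 25 °C; then DMAP, toluene, 80 °C, high dilution
Reagents that add atoms: none
Why: Yamaguchi lactonisation activates the C19 acid as a mixed anhydride and the 6β-hydroxyl attacks it with retention at C6, which should close the γ-lactone trans to both carbocycles, the configurations at C4, C5 and C6 having been fixed in steps 8, 5 and 1.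

Compound list

1 | (R)-4-(tert-butyldimethylsilyloxy)cyclohex-2-en-1-one | O=C1C=C[C@H](O[Si](C)(C)C(C)(C)C)CC1 | starting material
2 | (4R,6R)-4-(tert-butyldimethylsilyloxy)-6-methylcyclohex-2-en-1-one (4,6-trans) | O=C1C=C[C@H](O[Si](C)(C)C(C)(C)C)C[C@H]1C | intermediate
3 | (4R,6R)-4-(tert-butyldimethylsilyloxy)-2-iodo-6-methylcyclohex-2-en-1-one | O=C1C(I)=C[C@H](O[Si](C)(C)C(C)(C)C)C[C@H]1C | intermediate
4 | methyl (3R,5R)-3-(tert-butyldimethylsilyloxy)-5-methyl-6-oxocyclohex-1-ene-1-carboxylate | COC(=O)C1=C[C@H](O[Si](C)(C)C(C)(C)C)C[C@@H](C)C1=O | intermediate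
5 | pent-1-en-3-one | C=CC(=O)CC | starting material
6 | (Z)-3-(trimethylsilyloxy)penta-1,3-diene | C=C/C(=C/C)O[Si](C)(C)C | intermediate
7 | Diels–Alder adduct: cis-fused decalin with 10β-CO2Me (C20), 5β-H, 6β-OSiMe2t-Bu, 8α-Me, 9-oxo, 4α-Me and a C2=C3 enol ether (3-OSiMe3) | COC(=O)[C@]12CC=C(O[Si](C)(C)C)[C@@H](C)[C@H]1[C@H](O[Si](C)(C)C(C)(C)C)C[C@@H](C)C2=O | intermediate
8 | C9 carbinol silyl ether: 7 with 9α-OSiMe3 and 9β-(but-3-enyl) in place of the ketone | COC(=O)[C@]12CC=C(O[Si](C)(C)C)[C@@H](C)[C@H]1[C@H](O[Si](C)(C)C(C)(C)C)C[C@@H](C)[C@]2(O[Si](C)(C)C)CCC=C | intermediate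
9 | Δ1-3-ketone: 8 with C1=C2–C3=O in ring A (4α-Me, 4β-H) | COC(=O)[C@]12C=CC(=O)[C@@H](C)[C@H]1[C@H](O[Si](C)(C)C(C)(C)C)C[C@@H](C)[C@]2(O[Si](C)(C)C)CCC=C | intermediate
10 | C4-quaternary enone: 9 with 4α-Me and 4β-CH2OBn (C19) | COC(=O)[C@]12C=CC(=O)[C@](C)(COCc3ccccc3)[C@H]1[C@H](O[Si](C)(C)C(C)(C)C)C[C@@H](C)[C@]2(O[Si](C)(C)C)CCC=C | intermediate
11 | vinyl triflate: 10 with C1H2, C2=C3 and 3-OSO2CF3 | COC(=O)[C@]12CC=C(OS(=O)(=O)C(F)(F)F)[C@](C)(COCc3ccccc3)[C@H]1[C@H](O[Si](C)(C)C(C)(C)C)C[C@@H](C)[C@]2(O[Si](C)(C)C)CCC=C | intermediate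
12 | Δ2-alkene ester: 10β-CO2Me, 5β-H, 4α-Me, 4β-CH2OBn, 6β-OSiMe2t-Bu, 8α-Me, 9α-OSiMe3, 9β-(but-3-enyl), C2=C3 | COC(=O)[C@]12CC=C[C@](C)(COCc3ccccc3)[C@H]1[C@H](O[Si](C)(C)C(C)(C)C)C[C@@H](C)[C@]2(O[Si](C)(C)C)CCC=C | intermediate
13 | 20-ol 9-O-trimethylsilyl ether: 12 with CH2OH (C20) in place of CO2Me | OC[C@]12CC=C[C@](C)(COCc3ccccc3)[C@H]1[C@H](O[Si](C)(C)C(C)(C)C)C[C@@H](C)[C@]2(O[Si](C)(C)C)CCC=C | intermediate
14 | 9α,20-diol: 13 with free 9α-OH | OC[C@]12CC=C[C@](C)(COCc3ccccc3)[C@H]1[C@H](O[Si](C)(C)C(C)(C)C)C[C@@H](C)[C@]2(O)CCC=C | intermediate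
15 | 20-O-(2-bromoethyl) sulfate of 14 (20-O–SO2–O–CH2CH2Br) | BrCCOS(=O)(=O)OC[C@]12CC=C[C@](C)(COCc3ccccc3)[C@H]1[C@H](O[Si](C)(C)C(C)(C)C)C[C@@H](C)[C@]2(O)CCC=C | intermediate
16 | tetrahydrofuran alcohol: 9α,13-epoxide (ring C) with 13-CH2OH (C16), 13RS; other groups as 15 | BrCCOS(=O)(=O)OC[C@]12CC=C[C@](C)(COCc3ccccc3)[C@H]1[C@H](O[Si](C)(C)C(C)(C)C)C[C@@H](C)[C@]24CCC(CO)O4 | intermediate
17 | tetrahydrofuran aldehyde: 16 with 13-CHO (13RS) | BrCCOS(=O)(=O)OC[C@]12CC=C[C@](C)(COCc3ccccc3)[C@H]1[C@H](O[Si](C)(C)C(C)(C)C)C[C@@H](C)[C@]24CCC(C=O)O4 | intermediate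
18 | tetrahydrofuran acid: 16 with 13-CO2H (9α,13-epoxy-16-oic acid, 13RS) | BrCCOS(=O)(=O)OC[C@]12CC=C[C@](C)(COCc3ccccc3)[C@H]1[C@H](O[Si](C)(C)C(C)(C)C)C[C@@H](C)[C@]24CCC(C(=O)O)O4 | intermediate
19 | ten-membered cyclic sulfate: (13R), C13 bears CO2H and C14H2–C15H2–O–SO2–O–C20 | O=S1(=O)OC[C@]23CC=C[C@](C)(COCc4ccccc4)[C@H]2[C@H](O[Si](C)(C)C(C)(C)C)C[C@@H](C)[C@]35CC[C@@](CCO1)(C(=O)O)O5 | intermediate
20 | (13R)-spirolactone sulfate: ring D closed (16,15-olide), 20-OSO3H | OS(=O)(=O)OC[C@]12CC=C[C@](C)(COCc3ccccc3)[C@H]1[C@H](O[Si](C)(C)C(C)(C)C)C[C@@H](C)[C@]24CC[C@]5(CCOC5=O)O4 | intermediate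
21 | (13R)-spirolactone C20 alcohol: 4α-Me, 4β-CH2OBn, 5β-H, 6β-OSiMe2t-Bu, 8α-Me, C2=C3, 20-OH | OC[C@]12CC=C[C@](C)(COCc3ccccc3)[C@H]1[C@H](O[Si](C)(C)C(C)(C)C)C[C@@H](C)[C@]24CC[C@]5(CCOC5=O)O4 | intermediate
22 | C20 acetate of 21 | CC(=O)OC[C@]12CC=C[C@](C)(COCc3ccccc3)[C@H]1[C@H](O[Si](C)(C)C(C)(C)C)C[C@@H](C)[C@]24CC[C@]5(CCOC5=O)O4 | intermediate
23 | C19 alcohol: ring A saturated, 4β-CH2OH, 20-OAc, 6β-OSiMe2t-Bu | CC(=O)OC[C@]12CCC[C@](C)(CO)[C@H]1[C@H](O[Si](C)(C)C(C)(C)C)C[C@@H](C)[C@]24CC[C@]5(CCOC5=O)O4 | intermediate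
24 | C19 aldehyde (4β-CHO) | CC(=O)OC[C@]12CCC[C@](C)(C=O)[C@H]1[C@H](O[Si](C)(C)C(C)(C)C)C[C@@H](C)[C@]24CC[C@]5(CCOC5=O)O4 | intermediate
25 | C19 acid (4β-CO2H), 6β-OSiMe2t-Bu | CC(=O)OC[C@]12CCC[C@](C)(C(=O)O)[C@H]1[C@H](O[Si](C)(C)C(C)(C)C)C[C@@H](C)[C@]24CC[C@]5(CCOC5=O)O4 | intermediate
26 | 6β-hydroxy C19 acid | CC(=O)OC[C@]12CCC[C@](C)(C(=O)O)[C@H]1[C@H](O)C[C@@H](C)[C@]24CC[C@]5(CCOC5=O)O4 | intermediate
27 | mixed anhydride of 26 with 2,4,6-trichlorobenzoic acid | CC(=O)OC[C@]12CCC[C@](C)(C(=O)OC(=O)c3c(Cl)cc(Cl)cc3Cl)[C@H]1[C@H](O)C[C@@H](C)[C@]24CC[C@]5(CCOC5=O)O4 | intermediate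
28 | (4S,5S,6R,8R,9R,10S,13R)-20-acetoxy-9,13-epoxylabdane-19,6:16,15-diolide | CC(=O)OC[C@@]12CCC[C@]3(C)C(=O)O[C@H](C[C@@H](C)[C@]14CC[C@]1(CCOC1=O)O4)[C@@H]23 | target

Total step count: 20. Longest linear sequence: 19 steps (steps 1–3 and 5–20; step 4 is the side branch).

Steps most likely to fail

Step 20 (lactonisation). The ring must close against strain: the γ-lactone is trans-fused to both rings of a cis-decalin, which forces boat-like six-membered rings, so intermolecular acylation or reopening on work-up may win over cyclisation. The fallback sets out from 26 and comes back at 28, and makes the C6–O bond by substitution at carbon instead of acyl transfer. Dess–Martin periodinane should oxidise 26 to the 6-oxo acid F1. NaBH4 should reduce it from the convex β-face to the 6α-hydroxy acid F2. An intramolecular Mitsunobu reaction (PPh3, diisopropyl azodicarboxylate) should then let the C19 carboxylate displace the activated 6α-oxygen with inversion, giving 28.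

Step 15 (key step). The amide base may substitute or eliminate at the 2-bromoethyl sulfate before C13 is deprotonated, or intermolecular alkylation may outrun the medium-ring closure. The fallback sets out from 18 and comes back at 20; it replaces the one-pot dianion cascade by a stepwise ester-enolate route. Me3SiCHN2 should give the methyl ester F3. KN(SiMe3)2 at −78 °C under high dilution should enolise it without attacking the tether and give the isolable ten-membered cyclic sulfate methyl ester F4. NaI in 2-butanone at 60 °C should open the cyclic sulfate at C15, and the γ-iodo ester should lactonise with loss of iodomethane to the sodium salt of 20, which is hydrolysed to 21 as in step 15.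

Step 5 (Diels–Alder reaction). Heating may cause loss of silanol and aromatisation of dienophile 4, or facial selectivity may erode because the C8 methyl group lies on the face the diene must use. The fallback sets out from 4 and 5 and comes back at 7; it makes no new compound (F0). It is a stepwise anionic annulation at −78 °C: the kinetic lithium dienolate of 5 (LiN(i-Pr)2) should add to C5 of 4 in a Michael addition, the resulting β-keto ester enolate should close ring A by a second, intramolecular Michael addition, and Me3SiCl should trap the ring-A enolate as 7.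

Further compounds

F1 | step 20 | 6-oxo acid: 26 with a C6 ketone | CC(=O)OC[C@]12CCC[C@](C)(C(=O)O)[C@H]1C(=O)C[C@@H](C)[C@]24CC[C@]5(CCOC5=O)O4
F2 | step 20 | 6α-hydroxy acid: C6 epimer of 26 | CC(=O)OC[C@]12CCC[C@](C)(C(=O)O)[C@H]1[C@@H](O)C[C@@H](C)[C@]24CC[C@]5(CCOC5=O)O4
F3 | step 15 | methyl ester of 18 (13RS) | BrCCOS(=O)(=O)OC[C@]12CC=C[C@](C)(COCc3ccccc3)[C@H]1[C@H](O[Si](C)(C)C(C)(C)C)C[C@@H](C)[C@]24CCC(C(=O)OC)O4
F4 | step 15 | ten-membered cyclic sulfate methyl ester (13R): methyl ester of 19 | O=S1(=O)OC[C@]23CC=C[C@](C)(COCc4ccccc4)[C@H]2[C@H](O[Si](C)(C)C(C)(C)C)C[C@@H](C)[C@]35CC[C@@](CCO1)(C(=O)OC)O5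
F0 | step 5 | none | none
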